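## The problem

Compound 44 is a germacranolide: a ten-membered carbocycle (C1–C10) trans-fused at C7–C8 to an α-methylene-γ-butyrolactone (O8–C12(=O)–C11=C13). It carries a cis-epoxide at C1–C2 next to the C3 ketone, a tertiary carbinol at C4, an acetate on O5, an (E)-but-2-enoate on O6 and a methyl-bearing centre at C10. Eight stereocentres must be set (C1, C2, C4, C5, C6, C7, C8, C10). C4–C7 are contiguous and can control one another on a six-membered ring. C10 lies across the macrocycle from them and is out of reach of ordinary 1,2- or 1,3-induction, and C1, C2 and C8 can only be set on the ten-membered ring by its conformation. The epoxy ketone, the exo-methylene lactone, the two esters (hydrolysis, O5/O6 acyl shift) and the C3/C4 α-ketol tolerate neither organometallic reagents nor strong base, so they must appear last and in a fixed order. Direct end-to-end closure of a ten-membered ring is costly in entropy and transannular strain. The enabling feature is that the C3 carbonyl and the C8 oxygen stand 1,6 to one another: joining C3 to C8 gives a cyclohexane-1,2-diol with a vinyl group (C1–C2) on C3 and an (E)-propenyl group (C9–C10–C14) on C8, the retron of an oxy-Cope ring expansion. C4 is quaternary, so the C3 carbonyl can later enolise only towards C2. A second feature is also used: on that cyclohexane C12 hangs from C7, cis-1,3 to O3, so the future lactone carbon can hold O3 as an acetal.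

## Retrosynthesis

**Esters last (44 → 40).** The O6 crotonate and O5 acetate C–O bonds are cut first, since neither ester survives the enolate, hydride or organometallic steps. This leads back through 43, 42 and 41 to 40, in which O6 is a 4-methoxyphenyl ether and O4/O5 a trans-fused acetonide. The two oxygens are already differentiated, and the O4/O5 pair needs no selectivity because only O5 is secondary. The forward steps must be mild: tetravalent cerium, dilute acetic acid and DMAP-catalysed acylation.

**Methylene, epoxide, enone (40 → 34).** C11=C13 is cut to lactone 37, the epoxide C–O bonds to the Z-enone 36, and C1=C2 to ketone 34. The order is forced. The exo-methylene lactone would compete with the enone for the peroxide anion, so epoxidation comes first. The C3 ketone is more acidic than the lactone, so the lactone can only be enolised once the ketone has become the non-enolisable epoxy ketone. In 34 the ketone enolises only towards C2 because C4 is quaternary.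

**Lactone (34 → 32 → 31).** The O8–C12 bond and the C12 oxidation level are traced to alcohol 32, in which C12 is still an acetal carbon bonded to O3 as an enol acetal. Alcohol 32 comes from ketone 31 by reduction. Carrying C12 as an acetal means no protecting group or separate oxidation-state change is needed on the side chain after the ring expansion. It also keeps C3 masked while C8 is reduced, so the two carbonyl positions are never present together as a 1,6-dione that could undergo transannular aldol reaction.

**Key disconnection (31 → 29).** Reconnecting C3–C8 and cutting C1–C10 gives the cyclohexane 29, the oxy-Cope precursor. A second free alkoxide on O3 was weighed within this same disconnection. It would leave the two carbonyl carbons undifferentiated in the product and give no control over the alkenyl additions that build the precursor. In 29, O3 is therefore joined to C12 as a bridged methyl acetal (a 2-oxabicyclo[3.3.1]nonane). The bridge holds the cyclohexane in the chair with both alkenyl groups equatorial, the arrangement required for the chair [3,3] shift. The forward step must form C1–C10 with the C10 configuration fixed by the E-propenyl geometry and the C3/C8 configurations.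

**Propenyl and the bridge (29 → 27 + 28 → 23).** The C8–C9 bond is cut to the bridged ketone 27 and (E)-1-bromoprop-1-ene 28. In 27 the carbonyl is flanked by two bridgeheads, so it cannot enolise and C7 is safe. One face is blocked by the axial C4 methyl group, so the nucleophile should enter over the oxa-bridge. Ketone 27 is traced through 26, 25 and 24 to the bridged acetal 23, which forms from aldehyde 21 when the C3 hydroxyl is released.

**C5 and C6 oxygens (21 → 19 → 18 → 17).** The C6–OAr bond is cut to the 5α,6α-epoxide 18, and that to the alkene 17. A trans-diaxial epoxide opening is the only reliable way to a trans-diol. It is done before the bridge is made, in the chair that keeps the C7 and C8 substituents equatorial. Attack at C6 is remote from the quaternary C4, and the aryl ether differentiates O6 from O5 in the same step.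

**C4 and the C3 carbinol (17 → 16 → 13 → 12 → 10 + 11).** The tertiary allylic diol 16 is traced to epoxy alcohol 13 by a selenide transposition, and 13 to propargylic alcohol 12 by hydroxyl-directed epoxidation. Alcohol 12 comes from enone 10 and ethynylmagnesium bromide 11. Ethynyl is preferred to vinyl as the C1–C2 unit at this stage for three reasons. A slim acetylide adds axially, trans to the C7 side chain. An alkyne is inert to the two epoxidations. An axial ethynyl group leaves the α face of C5=C6 open in step 10. It is reduced to vinyl (25) before the propenyl group arrives.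

**Ring and C7 (10 → 8 → 4 + 5).** The C8 oxygen is cut back to enone 8 (enolate oxidation), which is then disconnected at C7–C8 and C4=C5 into enal 4 and tert-butyl 3-oxopentanoate 5. An organocatalytic Michael–aldol annulation sets C7, the only stereocentre not derived from another. Carvone has the same ring, but its isopropenyl group would act as a second Cope partner next to the C8 alkoxide. Enone 8 carries a saturated two-carbon chain instead.

**Enal (4 → 2 + 3 → 1).** Cross-metathesis of silyl ether 2 with crotonaldehyde 3; 2 comes from but-3-en-1-ol 1.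

## Roads not taken

**Alternative 1:** The cut is C3–C4. The open-chain Z-enal methyl ketone A1, already carrying the lactone and the O5/O6 acetonide, would be closed with low-valent titanium (TiCl3(DME)1.5, Zn–Cu) to the ten-membered Z-allylic 3,4-diol A2. Merits: it is convergent, the Z C1=C2 bond is in place before ring closure, and the C3 allylic alcohol in A2 could direct a stereospecific epoxidation. That is a more dependable handle for the C1–C2 epoxide than the conformational control the chosen route relies on in step 24. Weak points: the quaternary C4 centre is created in the macrocyclisation itself, with only the ring-closing transition state to control it. Enal ketyls can couple through C1 as well as C3, and over-reduction to the alkene is a known side path. High dilution is needed, and the lactone must survive the reductant. Against the better epoxidation handle, the chosen plan sets C4 on a six-membered ring by a directed epoxidation, needs no macrocyclisation, and transfers C10 stereospecifically.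

**Alternative 2:** The cut is C4–C5. The seco compound A3, with epoxy ketone, methylene lactone and crotonate all present, would be enolised at C4 with Bu2BOTf and iPr2NEt and closed onto the C5 aldehyde to give macrocycle A4. Merits: it is the most convergent of the routes, and only PMB removal and acetylation would follow. In end-game step economy it is clearly better than the chosen route, which spends nine steps after ring formation. Weak points: a fully substituted boron enolate must form a quaternary centre while closing a ten-membered ring. The boron triflate and amine meet an epoxy ketone and a Michael-accepting lactone. The α-acyloxy aldehyde can epimerise or eliminate at C6. C4 and C5 are set with no precedent-based model for the sense. All the risk falls on the last C–C bond. The chosen plan accepts a longer end game in exchange for forming the ring on a robust intermediate.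

**Alternative 3:** The cut is C2–C8 of a hydroazulenone. The epoxy ketone A5 would condense with TsNHNH2 and fragment to the ten-membered ynone A6. Merits: the fragmentation is mild and stereospecific, and semi-hydrogenation of the C1≡C2 alkyne would guarantee the Z geometry. The chosen route cannot promise that in step 23. Weak points: A5 is a bicyclic compound with a tetrasubstituted ring-fusion epoxide and all of C3–C7 in place, itself a long synthesis. C10 is α to the C1 carbonyl in A5 and can epimerise before or during hydrazone formation. The cyclodecynone is strained. The C8 ketone in A6 sits next to C7 with a β-alkoxy group at C6. Against the assured alkene geometry, the chosen plan builds the ring from a monocyclic precursor and fixes C10 by chirality transfer rather than by an epimerisable centre.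

Key step: step 20

Convention and assumption: locants follow germacranolide numbering (C1–C15) on every intermediate; β is the ring face that carries the C7 side chain and α the opposite face; the annulation of step 3 is assumed to follow the usual facial model for diarylprolinol silyl ether iminium ions, which gives (S) at C7.

Step 1
Reactants: 1 but-3-en-1-ol
Product: 2 (but-3-en-1-yloxy)(tert-butyl)diphenylsilane
Conditions: tBuPh2SiCl, imidazole, CH2Cl2, 0 °C to rt
Reagents that add atoms: tert-butyl(chloro)diphenylsilane, CC(C)(C)[Si](Cl)(c1ccccc1)c1ccccc1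
Why: Standard silylation of a primary alcohol; this silyl ether survives the acid of step 3 and can be removed in step 12 beside a hindered secondary silyl ether.

Step 2
Reactants: 2 (but-3-en-1-yloxy)(tert-butyl)diphenylsilane; 3 (E)-but-2-enal
Product: 4 (E)-5-[(tert-butyldiphenylsilyl)oxy]pent-2-enal
Conditions: second-generation Hoveyda–Grubbs catalyst (2 mol %), excess 3, CH2Cl2, 40 °C
Reagents that add atoms: none
Why: Olefin cross-metathesis of a terminal alkene with crotonaldehyde, which is E-selective and driven by loss of propene.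

Step 3
Reactants: 4 (E)-5-[(tert-butyldiphenylsilyl)oxy]pent-2-enal; 5 tert-butyl 3-oxopentanoate
Product: 8 (5S)-5-{2-[(tert-butyldiphenylsilyl)oxy]ethyl}-2-methylcyclohex-2-en-1-one, via Michael adduct 6 (not isolated), via keto ester 7 (not isolated)
Conditions: (S)-2-[diphenyl(trimethylsilyloxy)methyl]pyrrolidine (10 mol %), PhCO2H (10 mol %), toluene, rt; then TsOH·H2O (20 mol %), 80 °C
Reagents that add atoms: none
Why: Iminium-catalysed Michael addition, then acid-mediated intramolecular aldol condensation, tert-butyl ester cleavage and decarboxylation (organocatalytic Robinson-type annulation). C7 is set in the Michael step: the keto ester adds to the face of the s-trans E-iminium ion not shielded by the diphenyl(silyloxy)methyl group.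

Step 4
Reactants: 8 (5S)-5-{2-[(tert-butyldiphenylsilyl)oxy]ethyl}-2-methylcyclohex-2-en-1-one
Product: 9 (5S,6S)-5-{2-[(tert-butyldiphenylsilyl)oxy]ethyl}-6-hydroxy-2-methylcyclohex-2-en-1-one (8α-hydroxy enone)
Conditions: LiN(iPr)2, THF, −78 °C; then 2-(benzenesulfonyl)-3-phenyloxaziridine, −78 °C
Reagents that add atoms: 2-(benzenesulfonyl)-3-phenyloxaziridine, O=S(=O)(N1OC1c1ccccc1)c1ccccc1
Why: Kinetic deprotonation can only occur at C8, the sole sp3 α-carbon; Davis oxidation of the enolate places the hydroxyl anti to the adjacent C7 side chain.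

Step 5
Reactants: 9 8α-hydroxy enone
Product: 10 (5S,6S)-5-{2-[(tert-butyldiphenylsilyl)oxy]ethyl}-2-methyl-6-[(triisopropylsilyl)oxy]cyclohex-2-en-1-one
Conditions: iPr3SiOTf, 2,6-lutidine, CH2Cl2, −78 to 0 °C
Reagents that add atoms: triisopropylsilyl trifluoromethanesulfonate, CC(C)[Si](OS(=O)(=O)C(F)(F)F)(C(C)C)C(C)C
Why: Silylation of a secondary alcohol; the bulky, non-chelating ether keeps O8 from steering step 6 by chelation and outlasts the primary silyl ether in step 12.

Step 6
Reactants: 10 8α-silyloxy enone; 11 ethynylmagnesium bromide (HC≡CMgBr)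
Product: 12 3α-ethynyl-3β-hydroxy-4-methyl-7β-{2-[(tert-butyldiphenylsilyl)oxy]ethyl}-8α-[(triisopropylsilyl)oxy]cyclohex-4-ene (ring carbons C3–C8)
Conditions: 11, CeCl3, THF, −78 to −20 °C
Reagents that add atoms: none
Why: 1,2-Addition of an acetylide to a cyclohexenone; the slim nucleophile attacks axially, trans to the pseudo-equatorial C7 side chain, giving the α-ethynyl β-alcohol, while the equatorial non-chelating O8 silyl ether does not override this.

Step 7
Reactants: 12 propargylic alcohol
Product: 13 4β,5β-epoxide of 12
Conditions: VO(acac)2 (5 mol %), tBuOOH, CH2Cl2, 0 °C to rt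
Reagents that add atoms: tert-butyl hydroperoxide, CC(C)(C)OO
Why: Hydroxyl-directed vanadium-catalysed epoxidation of an allylic alcohol delivers oxygen syn to the C3 hydroxyl, which sets C4 (β-oxygen, α-methyl); the alkyne is inert.

Step 8
Reactants: 13 4β,5β-epoxy alcohol
Product: 16 3α-ethynyl-4α-methylcyclohex-5-ene-3β,4β-diol with the 7β side chain and 8α-OTIPS, via hydroxy selenide 14 (not isolated), via selenoxide 15 (not isolated)
Conditions: (PhSe)2, NaBH4, EtOH, rt; then H2O2 (30%), pyridine, THF, 0 °C to rt
Reagents that add atoms: diphenyl diselenide, c1ccc(cc1)[Se][Se]c1ccccc1 (selenium is carried only in 14 and 15); hydrogen peroxide, OO (its oxygen is carried only in 15)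
Why: Sharpless–Lauer epoxide-to-allylic-alcohol transposition: selenolate opens the epoxide at the secondary C5 with inversion, and the selenoxide can only eliminate towards C6 because C4 has no hydrogen.

Step 9
Reactants: 16 tertiary allylic diol
Product: 17 3β,4β-O-isopropylidene acetal of 16
Conditions: 2-methoxypropene, PPTS (cat.), CH2Cl2, 0 °C to rt
Reagents that add atoms: 2-methoxypropene, C=C(C)OC
Why: Acetonide formation on a cis-diol; it caps both tertiary hydroxyls so that neither directs the next epoxidation to the β face, and it adds bulk to that face.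

Step 10
Reactants: 17 cis-acetonide
Product: 18 5α,6α-epoxide of 17
Conditions: mCPBA, NaHCO3, CH2Cl2, 0 °C
Reagents that add atoms: 3-chloroperoxybenzoic acid, OOC(=O)c1cccc(Cl)c1
Why: Prilezhaev epoxidation; in the half-chair with the C7 and C8 substituents pseudo-equatorial, the pseudo-axial C4–O bond and the dioxolane cover the β face, and the α face carries only the slim axial ethynyl group.

Step 11
Reactants: 18 5α,6α-epoxide
Product: 19 6β-(4-methoxyphenoxy)-5α-hydroxy derivative of 17
Conditions: 4-methoxyphenol, Cs2CO3, DMF, 100 °C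
Reagents that add atoms: 4-methoxyphenol, COc1ccc(O)cc1
Why: Trans-diaxial (Fürst–Plattner) epoxide opening: phenoxide attacks C6, remote from quaternary C4, from the β face in the chair that keeps the C7 and C8 substituents equatorial. This sets C5 (α-OH) and C6 (β-OAr) and differentiates the two oxygens.

Step 12
Reactants: 19 aryl ether alcohol
Product: 20 primary alcohol (C12–OH) of 19
Conditions: NH4F, MeOH, 50 °C
Reagents that add atoms: none
Why: Fluoride desilylation that is selective for the primary silyl ether over the hindered secondary triisopropylsilyl ether.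

Step 13
Reactants: 20 primary alcohol
Product: 21 C12 aldehyde
Conditions: TEMPO (10 mol %), PhI(OAc)2, CH2Cl2, rt
Reagents that add atoms: none
Why: Oxoammonium oxidation is selective for the primary alcohol over the hindered C5 hydroxyl; no lactol can form because O3 is still in the acetonide.

Step 14
Reactants: 21 C12 aldehyde
Product: 23 bridged methyl acetal (O3–C12 bond; 2-oxabicyclo[3.3.1]nonane; exo 12-OMe; 4β,5α-diol; 6β-OAr; 8α-OTIPS; 3α-ethynyl), via dimethyl acetal triol 22 (not isolated)
Conditions: CSA (cat.), MeOH, rt; then PPTS, benzene, 4 Å molecular sieves, 60 °C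
Reagents that add atoms: methanol, CO
Why: Acid methanolysis removes the labile di-tertiary acetonide and converts the aldehyde to its dimethyl acetal; on removal of methanol the C3 hydroxyl, cis-1,3 to the side chain, closes the six-membered bridged acetal (intramolecular transacetalisation). The C5 hydroxyl is trans and cannot reach, and the methoxy group takes the exo position because the endo position points into the carbocycle.

Step 15
Reactants: 23 bridged acetal diol
Product: 24 4β,5α-O-isopropylidene acetal of 23
Conditions: 2-methoxypropene, PPTS (cat.), CH2Cl2, 0 °C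
Reagents that add atoms: 2-methoxypropene, C=C(C)OC
Why: In the chair fixed by the bridge the C4 and C5 hydroxyls are trans-diequatorial, and kinetic acetalisation gives the trans-fused acetonide that protects both until step 26.

Step 16
Reactants: 24 ethynyl trans-acetonide
Product: 25 3α-vinyl analogue of 24
Conditions: H2 (1 atm), Pd/CaCO3 poisoned with Pb(OAc)2 (Lindlar catalyst), quinoline, EtOAc, rt
Reagents that add atoms: none
Why: Lindlar semi-hydrogenation of a terminal alkyne to the vinyl group; no other reducible group is present.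

Step 17
Reactants: 25 vinyl compound
Product: 26 8α-alcohol
Conditions: Bu4NF, THF, rt to 40 °C
Reagents that add atoms: none
Why: Fluoride cleavage of the only silyl ether left.

Step 18
Reactants: 26 8α-alcohol
Product: 27 bridged C8 ketone
Conditions: Dess–Martin periodinane, pyridine, CH2Cl2, rt
Reagents that add atoms: none
Why: Oxidation of the only free hydroxyl; the ketone lies between two bridgeheads and cannot enolise (Bredt), so C7 cannot epimerise.

Step 19
Reactants: 27 bridged C8 ketone; 28 (E)-1-bromoprop-1-ene
Product: 29 3α-vinyl-8β-[(E)-prop-1-enyl]-8α-hydroxy bridged acetal (oxy-Cope precursor)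
Conditions: 28, tBuLi (2 equiv), Et2O, −78 °C; then 27, THF, −78 to −40 °C
Reagents that add atoms: none
Why: Lithium–bromine exchange proceeds with retention of the E geometry, and the alkenyllithium adds to the non-enolisable ketone. The face under the carbocycle is blocked by the syn-axial C4 methyl group, so attack comes over the oxa-bridge and gives the trans arrangement with both alkenyl groups equatorial.

Step 20
Reactants: 29 oxy-Cope precursor
Product: 31 ten-membered C8 ketone with C3 as bridged methyl enol acetal (2Z-enol ether; 4,5-acetonide; 6-OAr; C10 methyl as in the target), via potassium enolate 30 (not isolated)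
Conditions: KH, 18-crown-6, THF, 0 °C to rt; then AcOH, −78 °C
Reagents that add atoms: none
Why: KH removes the C8 hydroxyl proton and 18-crown-6 frees the potassium alkoxide, which lowers the barrier of the [3,3] shift of the C1=C2–C3–C8–C9=C10 array (anionic oxy-Cope rearrangement); C1–C10 forms as C3–C8 breaks. The closest known reaction type is the anionic oxy-Cope ring expansion of 1,2-dialkenylcyclohexanols and 1,2-dialkenylcyclohexane-1,2-diol derivatives to cyclodec-5-enones and cyclodecane-1,6-diones. The ten-membered ring is not closed end to end: it arises by four-carbon ring expansion of the cyclohexane through a six-membered chair array, and the former oxa-bridge survives as an eight-membered enol acetal ring spanning C3 and C7. C10 is the only new stereocentre; it follows from the E geometry of the propenyl group (methyl equatorial in the chair array) and from the sense of the gauche relationship between the two alkenyl groups, which is fixed by the configurations at C3 and C8 and leads to the configuration of the target. The selectivity needed is chair over boat, and the acetal bridge secures it by locking the cyclohexane in the chair with both alkenyl groups equatorial. Only the C3–C8 bond is flanked by two alkenyl groups and the oxido substituent, so no other σ bond can take part. Because O3 is an acetal oxygen and not a second alkoxide, C3 emerges as an enol ether and C8 alone as an enolate, which is protonated at −78 °C before it can equilibrate towards C7 and expel the C6 aryloxide.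

Step 21
Reactants: 31 ten-membered ketone
Product: 32 (8R)-alcohol
Conditions: NaBH4, CeCl3·7H2O, MeOH, −78 °C
Reagents that add atoms: none
Why: Luche reduction under nearly neutral conditions, which suppresses enolisation towards C7 and loss of the C6 aryloxide. Hydride is expected to enter anti to the C7–C11 bond, which the acetal bridge holds over one face of the carbonyl, giving the 8R alcohol needed for the trans-fused lactone.

Step 22
Reactants: 32 (8R)-alcohol
Product: 34 8,12-lactone with free C3 ketone, via lactol 33 (not isolated)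
Conditions: oxalic acid (cat.), THF/H2O, 0 °C to rt; then TEMPO (10 mol %), PhI(OAc)2, CH2Cl2, rt
Reagents that add atoms: water, O
Why: Enol acetal hydrolysis (protonation at C2) releases the C3 ketone and the C12 aldehyde, which the C8 hydroxyl captures as a five-membered lactol; TEMPO/PhI(OAc)2 then oxidises the lactol to the lactone.

Step 23
Reactants: 34 keto lactone
Product: 36 (1Z)-enone, via silyl enol ether 35 (not isolated)
Conditions: LiN(SiMe3)2, Me3SiCl, THF, −78 °C; then Pd(OAc)2, MeCN, rt
Reagents that add atoms: chlorotrimethylsilane, C[Si](C)(C)Cl (silicon is carried only in 35)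
Why: Saegusa–Ito oxidation: the ketone is more acidic than the lactone and can enolise only towards C2 because C4 is quaternary. β-Hydride elimination from the palladium enolate gives the C1=C2 enone, expected as the less strained Z isomer of a cyclodec-2-enone.

Step 24
Reactants: 36 (1Z)-enone
Product: 37 (1S,2S)-1,2-epoxy-3-ketone
Conditions: tBuOOH, DBU, CH2Cl2, 0 °C
Reagents that add atoms: tert-butyl hydroperoxide, CC(C)(C)OO
Why: Weitz–Scheffer nucleophilic epoxidation: the peroxide anion adds to C1 on the outer face of the Z-enone, anti to ring carbon C9 with H10 eclipsing the double bond (allylic strain). This places oxygen syn to the C10 methyl group, the 1S,2S epoxide, and closure within the ring keeps it cis.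

Step 25
Reactants: 37 epoxy ketone lactone
Product: 40 α-methylene lactone, via Mannich base 38 (not isolated), via ammonium iodide 39 (not isolated)
Conditions: LiN(iPr)2, THF, −78 °C, then Me2N=CH2 I; then MeI, THF, rt; then NaHCO3, CH2Cl2/H2O, rt
Reagents that add atoms: N,N-dimethylmethyleneiminium iodide, C=[N+](C)C.[I-]; iodomethane, CI (its methyl is carried only in 39)
Why: Mannich reaction of the lactone enolate with Eschenmoser's salt, quaternisation and β-elimination give the exo-methylene group (C13); the epoxy ketone has no enolisable α-hydrogen, so the amide base acts on the lactone alone.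

Step 26
Reactants: 40 α-methylene lactone
Product: 41 4,5-diol
Conditions: AcOH/H2O (4:1), 40 °C
Reagents that add atoms: none
Why: Mild acid hydrolysis of the strained trans-fused acetonide; an epoxide next to a carbonyl is deactivated towards acid opening.

Step 27
Reactants: 41 4,5-diol
Product: 42 5-acetate
Conditions: Ac2O, pyridine, DMAP (cat.), CH2Cl2, 0 °C
Reagents that add atoms: acetic anhydride, CC(=O)OC(C)=O
Why: Acetylation of the secondary C5 hydroxyl; the tertiary C4 hydroxyl does not react under these conditions.

Step 28
Reactants: 42 5-acetate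
Product: 43 6-alcohol
Conditions: (NH4)2Ce(NO3)6, MeCN/H2O, 0 °C
Reagents that add atoms: none
Why: Oxidative dearylation of a 4-methoxyphenyl ether by tetravalent cerium; the arene leaves as benzoquinone and the C6–O bond is untouched, so C6 keeps its configuration.

Step 29
Reactants: 43 6-alcohol
Product: 44 CNP0358125.1
Conditions: (E)-but-2-enoic anhydride, DMAP, pyridine, CH2Cl2, 0 °C to rt
Reagents that add atoms: (E)-but-2-enoic anhydride, C/C=C/C(=O)OC(=O)/C=C/C
Why: DMAP-catalysed acylation of the C6 hydroxyl; the anhydride avoids the vinylketene pathway that deconjugates crotonyl chloride.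

## Compound list

1 | but-3-en-1-ol | C=CCCO | starting material
2 | (but-3-en-1-yloxy)(tert-butyl)diphenylsilane | C=CCCO[Si](c1ccccc1)(c1ccccc1)C(C)(C)C | intermediate
3 | (E)-but-2-enal | C/C=C/C=O | starting material
4 | (E)-5-[(tert-butyldiphenylsilyl)oxy]pent-2-enal | O=C/C=C/CCO[Si](c1ccccc1)(c1ccccc1)C(C)(C)C | intermediate
5 | tert-butyl 3-oxopentanoate | CCC(=O)CC(=O)OC(C)(C)C | starting material
6 | tert-butyl (3R)-5-[(tert-butyldiphenylsilyl)oxy]-3-(2-oxoethyl)-2-propanoylpentanoate (Michael adduct, C2 epimers) | CCC(=O)C(C(=O)OC(C)(C)C)[C@@H](CC=O)CCO[Si](c1ccccc1)(c1ccccc1)C(C)(C)C | intermediate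
7 | tert-butyl (6S)-6-{2-[(tert-butyldiphenylsilyl)oxy]ethyl}-3-methyl-2-oxocyclohex-3-ene-1-carboxylate (C1 epimers) | O=C1C(C)=CC[C@@H](CCO[Si](c2ccccc2)(c2ccccc2)C(C)(C)C)C1C(=O)OC(C)(C)C | intermediate
8 | (5S)-5-{2-[(tert-butyldiphenylsilyl)oxy]ethyl}-2-methylcyclohex-2-en-1-one | O=C1C(C)=CC[C@@H](CCO[Si](c2ccccc2)(c2ccccc2)C(C)(C)C)C1 | intermediate
9 | (5S,6S)-5-{2-[(tert-butyldiphenylsilyl)oxy]ethyl}-6-hydroxy-2-methylcyclohex-2-en-1-one | O=C1C(C)=CC[C@@H](CCO[Si](c2ccccc2)(c2ccccc2)C(C)(C)C)[C@@H]1O | intermediate
10 | (5S,6S)-5-{2-[(tert-butyldiphenylsilyl)oxy]ethyl}-2-methyl-6-[(triisopropylsilyl)oxy]cyclohex-2-en-1-one | O=C1C(C)=CC[C@@H](CCO[Si](c2ccccc2)(c2ccccc2)C(C)(C)C)[C@@H]1O[Si](C(C)C)(C(C)C)C(C)C | intermediate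
11 | ethynylmagnesium bromide | C#C[Mg]Br | starting material
12 | 3α-ethynyl-3β-hydroxy-4-methyl-7β-{2-[(tert-butyldiphenylsilyl)oxy]ethyl}-8α-[(triisopropylsilyl)oxy]cyclohex-4-ene | C#C[C@]1(O)C(C)=CC[C@@H](CCO[Si](c2ccccc2)(c2ccccc2)C(C)(C)C)[C@@H]1O[Si](C(C)C)(C(C)C)C(C)C | intermediate
13 | 4β,5β-epoxide of 12 (3α-ethynyl, 3β-OH, 4α-methyl) | C#C[C@]1(O)[C@@]2(C)O[C@H]2C[C@@H](CCO[Si](c3ccccc3)(c3ccccc3)C(C)(C)C)[C@@H]1O[Si](C(C)C)(C(C)C)C(C)C | intermediate
14 | 5α-(phenylselanyl)-3β,4β-diol (hydroxy selenide) | C#C[C@]1(O)[C@@](C)(O)[C@H]([Se]c2ccccc2)C[C@@H](CCO[Si](c2ccccc2)(c2ccccc2)C(C)(C)C)[C@@H]1O[Si](C(C)C)(C(C)C)C(C)C | intermediate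
15 | selenoxide of 14 (selenium epimers) | C#C[C@]1(O)[C@@](C)(O)[C@H]([Se](=O)c2ccccc2)C[C@@H](CCO[Si](c2ccccc2)(c2ccccc2)C(C)(C)C)[C@@H]1O[Si](C(C)C)(C(C)C)C(C)C | intermediate
16 | 3α-ethynyl-4α-methylcyclohex-5-ene-3β,4β-diol with the 7β side chain and 8α-OTIPS | C#C[C@]1(O)[C@@](C)(O)C=C[C@@H](CCO[Si](c2ccccc2)(c2ccccc2)C(C)(C)C)[C@@H]1O[Si](C(C)C)(C(C)C)C(C)C | intermediate
17 | 3β,4β-O-isopropylidene acetal of 16 | C#C[C@]1(OC(C)(C)O2)[C@]2(C)C=C[C@@H](CCO[Si](c3ccccc3)(c3ccccc3)C(C)(C)C)[C@@H]1O[Si](C(C)C)(C(C)C)C(C)C | intermediate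
18 | 5α,6α-epoxide of 17 | C#C[C@]1(OC(C)(C)O2)[C@]2(C)[C@@H]3O[C@@H]3[C@@H](CCO[Si](c4ccccc4)(c4ccccc4)C(C)(C)C)[C@@H]1O[Si](C(C)C)(C(C)C)C(C)C | intermediate
19 | 6β-(4-methoxyphenoxy)-5α-hydroxy compound (3β,4β-acetonide, 8α-OTIPS, C12 silyl ether) | C#C[C@]1(OC(C)(C)O2)[C@]2(C)[C@H](O)[C@@H](Oc3ccc(OC)cc3)[C@@H](CCO[Si](c3ccccc3)(c3ccccc3)C(C)(C)C)[C@@H]1O[Si](C(C)C)(C(C)C)C(C)C | intermediate
20 | C12 primary alcohol of 19 | C#C[C@]1(OC(C)(C)O2)[C@]2(C)[C@H](O)[C@@H](Oc3ccc(OC)cc3)[C@@H](CCO)[C@@H]1O[Si](C(C)C)(C(C)C)C(C)C | intermediate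
21 | C12 aldehyde | C#C[C@]1(OC(C)(C)O2)[C@]2(C)[C@H](O)[C@@H](Oc3ccc(OC)cc3)[C@@H](CC=O)[C@@H]1O[Si](C(C)C)(C(C)C)C(C)C | intermediate
22 | 3β,4β,5α-triol C12 dimethyl acetal | C#C[C@]1(O)[C@@](C)(O)[C@H](O)[C@@H](Oc2ccc(OC)cc2)[C@@H](CC(OC)OC)[C@@H]1O[Si](C(C)C)(C(C)C)C(C)C | intermediate
23 | bridged methyl acetal (O3–C12; exo-OMe; 4β,5α-diol; 6β-OAr; 8α-OTIPS; 3α-ethynyl) | C#C[C@]1(O[C@@H](OC)C2)[C@@](C)(O)[C@H](O)[C@@H](Oc3ccc(OC)cc3)[C@@H]2[C@@H]1O[Si](C(C)C)(C(C)C)C(C)C | intermediate
24 | 4β,5α-O-isopropylidene acetal of 23 | C#C[C@]1(O[C@@H](OC)C2)[C@@]3(C)OC(C)(C)O[C@@H]3[C@@H](Oc4ccc(OC)cc4)[C@@H]2[C@@H]1O[Si](C(C)C)(C(C)C)C(C)C | intermediate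
25 | 3α-vinyl analogue of 24 | C=C[C@]1(O[C@@H](OC)C2)[C@@]3(C)OC(C)(C)O[C@@H]3[C@@H](Oc4ccc(OC)cc4)[C@@H]2[C@@H]1O[Si](C(C)C)(C(C)C)C(C)C | intermediate
26 | 8α-alcohol | C=C[C@]1(O[C@@H](OC)C2)[C@@]3(C)OC(C)(C)O[C@@H]3[C@@H](Oc4ccc(OC)cc4)[C@@H]2[C@@H]1O | intermediate
27 | bridged C8 ketone | C=C[C@]1(O[C@@H](OC)C2)[C@@]3(C)OC(C)(C)O[C@@H]3[C@@H](Oc4ccc(OC)cc4)[C@@H]2C1=O | intermediate
28 | (E)-1-bromoprop-1-ene | C/C=C/Br | starting material
29 | 3α-vinyl-8β-[(E)-prop-1-enyl]-8α-hydroxy bridged acetal (oxy-Cope precursor) | C=C[C@]1(O[C@@H](OC)C2)[C@@]3(C)OC(C)(C)O[C@@H]3[C@@H](Oc4ccc(OC)cc4)[C@@H]2[C@@]1(O)/C=C/C | intermediate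
30 | potassium C8 enolate of 31 | [K+].[O-]/C1=C\[C@@H](C)C/C=C2\O[C@@H](OC)C[C@@H]1[C@H](Oc3ccc(OC)cc3)[C@H]3OC(C)(C)O[C@]23C | intermediate
31 | ten-membered C8 ketone with C3 as bridged methyl enol acetal | O=C1C[C@@H](C)C/C=C2\O[C@@H](OC)C[C@@H]1[C@H](Oc3ccc(OC)cc3)[C@H]3OC(C)(C)O[C@]23C | intermediate
32 | (8R)-alcohol of 31 | O[C@@H]1C[C@@H](C)C/C=C2\O[C@@H](OC)C[C@@H]1[C@H](Oc3ccc(OC)cc3)[C@H]3OC(C)(C)O[C@]23C | intermediate
33 | 8,12-lactol with C3 ketone (C12 anomers) | C1C(O)O[C@@H]2C[C@@H](C)CCC(=O)[C@@]3(C)OC(C)(C)O[C@@H]3[C@@H](Oc3ccc(OC)cc3)[C@@H]12 | intermediate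
34 | 8,12-lactone with C3 ketone (4,5-acetonide, 6-OAr) | C1C(=O)O[C@@H]2C[C@@H](C)CCC(=O)[C@@]3(C)OC(C)(C)O[C@@H]3[C@@H](Oc3ccc(OC)cc3)[C@@H]12 | intermediate
35 | C2=C3 trimethylsilyl enol ether of 34 (geometry not defined) | C1C(=O)O[C@@H]2C[C@@H](C)CC=C(O[Si](C)(C)C)[C@@]3(C)OC(C)(C)O[C@@H]3[C@@H](Oc3ccc(OC)cc3)[C@@H]12 | intermediate
36 | (1Z)-en-3-one | C1C(=O)O[C@@H]2C[C@@H](C)/C=C\C(=O)[C@@]3(C)OC(C)(C)O[C@@H]3[C@@H](Oc3ccc(OC)cc3)[C@@H]12 | intermediate
37 | (1S,2S)-1,2-epoxy-3-ketone | C1C(=O)O[C@@H]2C[C@@H](C)[C@@H]4O[C@@H]4C(=O)[C@@]3(C)OC(C)(C)O[C@@H]3[C@@H](Oc3ccc(OC)cc3)[C@@H]12 | intermediate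
38 | 11-[(dimethylamino)methyl] lactone (C11 epimers) | CN(C)CC1C(=O)O[C@@H]2C[C@@H](C)[C@@H]4O[C@@H]4C(=O)[C@@]3(C)OC(C)(C)O[C@@H]3[C@@H](Oc3ccc(OC)cc3)[C@@H]12 | intermediate
39 | trimethylammonium iodide of 38 | C[N+](C)(C)CC1C(=O)O[C@@H]2C[C@@H](C)[C@@H]4O[C@@H]4C(=O)[C@@]3(C)OC(C)(C)O[C@@H]3[C@@H](Oc3ccc(OC)cc3)[C@@H]12.[I-] | intermediate
40 | α-methylene lactone (4,5-acetonide, 6-OAr) | C=C1C(=O)O[C@@H]2C[C@@H](C)[C@@H]4O[C@@H]4C(=O)[C@@]3(C)OC(C)(C)O[C@@H]3[C@@H](Oc3ccc(OC)cc3)[C@@H]12 | intermediate
41 | 4,5-diol | C=C1C(=O)O[C@@H]2C[C@@H](C)[C@@H]3O[C@@H]3C(=O)[C@@](C)(O)[C@H](O)[C@@H](Oc3ccc(OC)cc3)[C@@H]12 | intermediate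
42 | 5-acetate | C=C1C(=O)O[C@@H]2C[C@@H](C)[C@@H]3O[C@@H]3C(=O)[C@@](C)(O)[C@H](OC(C)=O)[C@@H](Oc3ccc(OC)cc3)[C@@H]12 | intermediate
43 | 6-alcohol | C=C1C(=O)O[C@@H]2C[C@@H](C)[C@@H]3O[C@@H]3C(=O)[C@@](C)(O)[C@H](OC(C)=O)[C@@H](O)[C@@H]12 | intermediate
44 | CNP0358125.1 (1S,2S,4S,5R,6S,7S,8R,10R) | C=C1C(=O)O[C@@H]2C[C@@H](C)[C@@H]3O[C@@H]3C(=O)[C@@](C)(O)[C@H](OC(C)=O)[C@@H](OC(=O)/C=C/C)[C@@H]12 | target

## Step count and least certain steps

Total: 29 steps. Longest linear sequence: 29 steps, from but-3-en-1-ol (1); compounds 3, 5, 11 and 28 are bought.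

**Step 20 (key step).** The likeliest failure is not the [3,3] shift but what the free alkoxide and enolate do around it. One path is heterolytic fragmentation of the congested tertiary alkoxide. The other is proton transfer that moves the C8 enolate towards C7, followed by β-elimination of the C6 aryloxide; the potassium enolate is long-lived and aryloxide is a good leaving group. Fallback: a neutral thermal silyloxy-Cope rearrangement. Starting from 29, silylation (Me3SiOTf, 2,6-lutidine) gives the C8 trimethylsilyl ether F1. Heating F1 in toluene (sealed tube, about 200 °C) gives the bis-enol ether F2 without any alkoxide or enolate. K2CO3 in MeOH then cleaves the silyl enol ether of F2 selectively and rejoins the route at 31.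

**Step 21.** Poor or inverted facial selectivity in the hydride addition is possible. The face preference rests on a conformational argument for a bridged ten-membered ring, and a Felkin-type approach anti to C6 instead of C11 would give the 8-epimer. Fallback: invert rather than re-reduce. The (8S)-alcohol F3, if it is what forms from 31, is subjected to a Mitsunobu reaction (4-nitrobenzoic acid, PPh3, DIAD) to give the (8R)-4-nitrobenzoate F4. Methanolysis (K2CO3, MeOH) of F4 rejoins the route at 32.

**Step 24.** Facial selectivity of the peroxide addition depends on the Z-enone reacting through the conformer assumed, and the intermediate enolate may also close to the trans epoxide. Fallback: replace substrate control by catalyst control. Starting from 36, a La(OiPr)3/BINOL/Ph3As=O/tBuOOH epoxidation is used; it is known to convert cis-enones to cis-epoxy ketones, and the BINOL enantiomer is chosen to give 37. No new compound is involved.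

**Step 23.** β-Hydride elimination and palladium hydride re-addition may deliver the E enone or a mixture, since the geometry is decided by the conformation of the palladium enolate and not by the substrate. Fallback: a halogenation–elimination under equilibrating conditions. Starting from 34 by way of 35, NBS gives the 2-bromo ketone F5. Treating F5 with Li2CO3 and LiBr in DMF at 100 °C eliminates HBr and allows the enone to settle as the more stable Z isomer, rejoining the route at 36.

**Step 14.** Incomplete closure of the bridge is the risk. The transacetalisation is an equilibrium, and the bridged form puts the 8α-silyloxy group syn-axial to the C4 methyl group, so the open dimethyl acetal may persist. Fallback: make the bridge irreversibly at the lactone level. Starting from 20, CSA in MeOH removes the acetonide to give the tetraol F6. TEMPO/PhI(OAc)2 oxidises the primary alcohol of F6 and traps the lactol with O3 as the bridged δ-lactone F7. iBu2AlH at −78 °C reduces F7 to the bridged lactol F8, and PPTS in MeOH converts F8 to the methyl acetal, rejoining the route at 23.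

## Further compounds

F1 | step 20 | C8 trimethylsilyl ether of 29 | C=C[C@]1(O[C@@H](OC)C2)[C@@]3(C)OC(C)(C)O[C@@H]3[C@@H](Oc4ccc(OC)cc4)[C@@H]2[C@@]1(O[Si](C)(C)C)/C=C/C
F2 | step 20 | ten-membered C8 trimethylsilyl enol ether with C3 bridged enol acetal | C[Si](C)(C)O/C1=C\[C@@H](C)C/C=C2\O[C@@H](OC)C[C@@H]1[C@H](Oc3ccc(OC)cc3)[C@H]3OC(C)(C)O[C@]23C
F3 | step 21 | (8S)-alcohol, C8 epimer of 32 | O[C@H]1C[C@@H](C)C/C=C2\O[C@@H](OC)C[C@@H]1[C@H](Oc3ccc(OC)cc3)[C@H]3OC(C)(C)O[C@]23C
F4 | step 21 | (8R)-4-nitrobenzoate of 32 | O=C(O[C@@H]1C[C@@H](C)C/C=C2\O[C@@H](OC)C[C@@H]1[C@H](Oc3ccc(OC)cc3)[C@H]3OC(C)(C)O[C@]23C)c1ccc(cc1)[N+](=O)[O-]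
F0 | step 24 | none | none
F5 | step 23 | 2-bromo derivative of 34 (C2 epimers) | C1C(=O)O[C@@H]2C[C@@H](C)CC(Br)C(=O)[C@@]3(C)OC(C)(C)O[C@@H]3[C@@H](Oc3ccc(OC)cc3)[C@@H]12
F6 | step 14 | 3β,4β,5α,12-tetraol from 20 | C#C[C@]1(O)[C@@](C)(O)[C@H](O)[C@@H](Oc2ccc(OC)cc2)[C@@H](CCO)[C@@H]1O[Si](C(C)C)(C(C)C)C(C)C
F7 | step 14 | bridged δ-lactone (O3–C12) | C#C[C@]1(OC(=O)C2)[C@@](C)(O)[C@H](O)[C@@H](Oc3ccc(OC)cc3)[C@@H]2[C@@H]1O[Si](C(C)C)(C(C)C)C(C)C
F8 | step 14 | bridged lactol (C12 anomers) | C#C[C@]1(OC(O)C2)[C@@](C)(O)[C@H](O)[C@@H](Oc3ccc(OC)cc3)[C@@H]2[C@@H]1O[Si](C(C)C)(C(C)C)C(C)C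
A1 | alternative 1 | open-chain Z-enal methyl ketone with lactone and 5,6-acetonide | O=C/C=C\[C@H](C)C[C@H]1OC(=O)C[C@@H]1[C@@H]1OC(C)(C)O[C@H]1C(C)=O
A2 | alternative 1 | ten-membered Z-allylic 3,4-diol | O[C@@H]1/C=C\[C@H](C)C[C@H]2OC(=O)C[C@@H]2[C@@H]2OC(C)(C)O[C@H]2[C@]1(C)O
A3 | alternative 2 | seco C5 aldehyde with C3 α-(4-methoxybenzyloxy)ethyl ketone (C4 epimers) | O=C[C@@H](OC(=O)/C=C/C)[C@H]1C(=C)C(=O)O[C@@H]1C[C@@H](C)[C@@H]1O[C@@H]1C(=O)C(C)OCc1ccc(OC)cc1
A4 | alternative 2 | 5-deacetyl target as its C4 4-methoxybenzyl ether | C=C1C(=O)O[C@@H]2C[C@@H](C)[C@@H]3O[C@@H]3C(=O)[C@@](C)(OCc3ccc(OC)cc3)[C@H](O)[C@@H](OC(=O)/C=C/C)[C@@H]12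
A5 | alternative 3 | hydroazulenone 2,8-epoxide (epoxide face not defined) | C[C@@H]1CC23OC2(C1=O)[C@@H](O[Si](C)(C)C(C)(C)C)[C@@](C)(OCOC)[C@H](OCOC)[C@@H](OCc1ccc(OC)cc1)[C@H]3CC(=O)OC
A6 | alternative 3 | ten-membered 1-yn-8-one | O=C1C[C@@H](C)C#C[C@@H](O[Si](C)(C)C(C)(C)C)[C@@](C)(OCOC)[C@H](OCOC)[C@@H](OCc2ccc(OC)cc2)[C@H]1CC(=O)OC
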